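## Retrosynthetic overview

1. Target 23 comes from acetylation of the C12 carbinol 22, which comes from methanolysis of a ten-membered lactone 21 that ties C1 to O12.
2. Lactone 21 comes from ring-closing metathesis of the C12 hex-5-enoate 20, forming C5=C6. The feature used: in the 7E isomer, C6 and O12 lie on the same side of the exocyclic C7=C8 bond of the five-membered ring (C8–C12), so O12–C1–C2–C3–C4–C5=C6–C7=C8–C12 closes as a ten-membered ring that can hold C5=C6 only as cis.
3. Ester 20 comes from esterification of the tertiary alcohol 18 with hex-5-enoic acid; C7=C8 comes from aldol condensation of acrolein with the 2-chloro-4-silyloxy-4-octenylcyclopentenone 12.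
4. Enone 12 comes from the chlorinated isobutyl enol ether of cyclopentane-1,3-dione by C12–C13 alkylation, reagent-controlled enolate hydroxylation (sets C12) and Stork–Danheiser carbonyl transposition.
5. Ring order: the five-membered ring is present in the starting dione; the ten-membered lactone (step 12) is the only ring formed and is opened again in step 13.

Key step: step 12

Assumption: target atoms carry prostanoid numbers (C1 ester carbon, ring C8–C12, C9 ketone, C10 chloro carbon, C12 carbinol carbon, C13–C20 octenyl chain), and the (−)-enantiomer of the oxaziridine in step 5 is taken, by analogy with 2-alkyl-1-tetralone enolates, to give the (5S)-carbinol; should the opposite sense be found, the (+)-enantiomer is used with no other change.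

## Route

Step 1
Reactants: 1 cyclopentane-1,3-dione
Product: 2 3-(2-methylpropoxy)cyclopent-2-en-1-one
Conditions: i-BuOH, TsOH·H2O (cat.), toluene, reflux, Dean–Stark
Reagents that add atoms: 2-methylpropan-1-ol CC(C)CO
Why: Acid-catalysed enol etherification of the symmetric 1,3-dione with azeotropic removal of water gives the vinylogous ester without any regiochemical question.

Step 2
Reactants: 2 3-(2-methylpropoxy)cyclopent-2-en-1-one
Product: 3 2-chloro-3-(2-methylpropoxy)cyclopent-2-en-1-one
Conditions: NCS, CH2Cl2, 0 °C → rt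
Reagents that add atoms: N-chlorosuccinimide O=C1CCC(=O)N1Cl
Why: Electrophilic α-chlorination of a β-alkoxy enone; the α-carbon is the only nucleophilic carbon of the vinylogous ester.

Step 3
Reactants: 4 (2Z)-oct-2-en-1-ol
Product: 5 (2Z)-1-bromooct-2-ene
Conditions: CBr4, PPh3, CH2Cl2, 0 °C
Reagents that add atoms: carbon tetrabromide BrC(Br)(Br)Br
Why: Appel bromination by SN2 displacement of the alkoxyphosphonium ion at the primary allylic carbon, which at 0 °C should leave the Z alkene untouched.

Step 4
Reactants: 3 2-chloro-3-(2-methylpropoxy)cyclopent-2-en-1-one; 5 (2Z)-1-bromooct-2-ene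
Product: 7 racemic 2-chloro-3-(2-methylpropoxy)-5-[(2Z)-oct-2-en-1-yl]cyclopent-2-en-1-one, via lithium enolate 6 (not isolated)
Conditions: LiN(i-Pr)2, THF, −78 °C; then 5, DMPU, −78 → −30 °C
Reagents that add atoms: none
Why: Stork–Danheiser kinetic α'-deprotonation of the vinylogous ester and SN2 alkylation of the cross-conjugated enolate by the primary allylic bromide; the new centre is racemic and is erased on enolisation in step 5.

Step 5
Reactants: 7 racemic 2-chloro-3-(2-methylpropoxy)-5-[(2Z)-oct-2-en-1-yl]cyclopent-2-en-1-one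
Product: 9 (5S)-2-chloro-5-hydroxy-3-(2-methylpropoxy)-5-[(2Z)-oct-2-en-1-yl]cyclopent-2-en-1-one, via potassium enolate 8 (not isolated)
Conditions: KN(SiMe3)2, THF, −78 °C; then (−)-[(8,8-dichlorocamphoryl)sulfonyl]oxaziridine, −78 → −50 °C; AcOH quench
Reagents that add atoms: (−)-[(8,8-dichlorocamphoryl)sulfonyl]oxaziridine (from (1R)-(−)-10-camphorsulfonic acid) O=S1(=O)C[C@]23CC[C@H](C2(C)C)C(Cl)(Cl)[C@@]34O[N@@]14
Why: Davis asymmetric enolate hydroxylation, in which the tetrasubstituted α'-enolate attacks the oxaziridine oxygen and the camphor framework of the reagent selects the enolate face, setting the quaternary carbinol centre (C12 of the target) by reagent control.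

Step 6
Reactants: 9 (5S)-2-chloro-5-hydroxy-3-(2-methylpropoxy)-5-[(2Z)-oct-2-en-1-yl]cyclopent-2-en-1-one
Product: 10 (5S)-5-(tert-butyldimethylsilyloxy)-2-chloro-3-(2-methylpropoxy)-5-[(2Z)-oct-2-en-1-yl]cyclopent-2-en-1-one
Conditions: TBSOTf, 2,6-lutidine, CH2Cl2, −78 → 0 °C
Reagents that add atoms: tert-butyldimethylsilyl trifluoromethanesulfonate CC(C)(C)[Si](C)(C)OS(=O)(=O)C(F)(F)F
Why: Silylation of the tertiary α-ketol by the silyl triflate with a hindered pyridine base, so that the hydride and amide-base steps that follow meet no free hydroxyl.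

Step 7
Reactants: 10 (5S)-5-(tert-butyldimethylsilyloxy)-2-chloro-3-(2-methylpropoxy)-5-[(2Z)-oct-2-en-1-yl]cyclopent-2-en-1-one
Product: 12 (4S)-4-(tert-butyldimethylsilyloxy)-2-chloro-4-[(2Z)-oct-2-en-1-yl]cyclopent-2-en-1-one, via allylic alcohol 11 (not isolated)
Conditions: i-Bu2AlH, toluene, −78 °C; then 1 M aq. HCl, THF, 0 °C → rt
Reagents that add atoms: water O
Why: Stork–Danheiser carbonyl transposition: 1,2-reduction of the vinylogous ester carbonyl, then acid ionises the allylic alcohol to an alkoxyallyl cation that water captures at the alkoxy-bearing carbon with loss of isobutanol; the quaternary centre is not involved and the tertiary silyl ether resists dilute acid.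

Step 8
Reactants: 12 (4S)-4-(tert-butyldimethylsilyloxy)-2-chloro-4-[(2Z)-oct-2-en-1-yl]cyclopent-2-en-1-one; 13 acrolein
Product: 15 (4S)-4-(tert-butyldimethylsilyloxy)-2-chloro-5-(1-hydroxyprop-2-en-1-yl)-4-[(2Z)-oct-2-en-1-yl]cyclopent-2-en-1-one (diastereomer mixture), via lithium enolate 14 (not isolated)
Conditions: LiN(i-Pr)2, THF, −78 °C; then 13, −78 °C; AcOH quench at −78 °C
Reagents that add atoms: none
Why: Aldol addition: the kinetic lithium enolate at the only enolisable carbon (C8) adds 1,2 to acrolein at low temperature; both new centres are removed in step 9.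

Step 9
Reactants: 15 (4S)-4-(tert-butyldimethylsilyloxy)-2-chloro-5-(1-hydroxyprop-2-en-1-yl)-4-[(2Z)-oct-2-en-1-yl]cyclopent-2-en-1-one
Product: 17 (4R,5E)-4-(tert-butyldimethylsilyloxy)-2-chloro-4-[(2Z)-oct-2-en-1-yl]-5-(prop-2-en-1-ylidene)cyclopent-2-en-1-one, via allylic mesylate 16 (not isolated)
Conditions: MsCl, Et3N (excess), CH2Cl2, −20 °C → rt
Reagents that add atoms: none
Why: Mesylation followed by amine-induced E1cB elimination through the enolate gives the conjugated exocyclic alkene; the E isomer, with the vinyl group away from the carbonyl oxygen, should be favoured, and any 7Z isomer is removed by chromatography.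

Step 10
Reactants: 17 (4R,5E)-4-(tert-butyldimethylsilyloxy)-2-chloro-4-[(2Z)-oct-2-en-1-yl]-5-(prop-2-en-1-ylidene)cyclopent-2-en-1-one
Product: 18 (4R,5E)-2-chloro-4-hydroxy-4-[(2Z)-oct-2-en-1-yl]-5-(prop-2-en-1-ylidene)cyclopent-2-en-1-one
Conditions: HF·pyridine, THF, 0 °C → rt
Reagents that add atoms: none
Why: Fluoride cleavage of the Si–O bond under acidic rather than basic conditions, which should spare the base-sensitive cross-conjugated dienone.

Step 11
Reactants: 18 (4R,5E)-2-chloro-4-hydroxy-4-[(2Z)-oct-2-en-1-yl]-5-(prop-2-en-1-ylidene)cyclopent-2-en-1-one; 19 hex-5-enoic acid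
Product: 20 (1R,5E)-3-chloro-1-[(2Z)-oct-2-en-1-yl]-4-oxo-5-(prop-2-en-1-ylidene)cyclopent-2-en-1-yl hex-5-enoate
Conditions: DCC, DMAP, CH2Cl2, 0 °C → rt (excess 19 and DCC)
Reagents that add atoms: none
Why: Steglich esterification, in which DMAP turns the O-acylisourea into an acylpyridinium ion reactive enough to acylate the tertiary alcohol without touching the C12–O bond.

Step 12
Reactants: 20 (1R,5E)-3-chloro-1-[(2Z)-oct-2-en-1-yl]-4-oxo-5-(prop-2-en-1-ylidene)cyclopent-2-en-1-yl hex-5-enoate
Product: 21 (5Z,7E,12R,14Z)-10-chloro-12-hydroxy-9-oxoprosta-5,7,10,14-tetraenoic acid 1,12-lactone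
Conditions: RuCl2(H2IMes)(=CH-C6H4-2-O-i-Pr) (second-generation Hoveyda–Grubbs catalyst, 10 mol%), 1,4-benzoquinone (20 mol%), toluene, 0.5 mM by slow addition of 20, 60 °C, Ar sparge
Reagents that add atoms: none
Why: Olefin metathesis by the Chauvin mechanism: the catalyst initiates at the unhindered, electron-neutral hexenoate terminus, and the resulting alkylidene at C5 undergoes [2+2] cycloaddition and cycloreversion with the terminal CH2=C6 alkene, forming C5=C6 and releasing ethene. The closest known reaction type is diene–ene ring-closing metathesis to ten-membered lactones. The one ring closed is the ten-membered lactone (O12, C1–C8, C12), closed at C5=C6 as a macrocyclic ring-closing metathesis; it is possible only because the 7E geometry holds C6 on the C12 side of the exocyclic C7=C8 bond, so a 7Z isomer cannot cyclise. No stereocentre is formed; the alkene geometry is set by the ring, since with C7=C8 already cis within the ten-membered ring a trans C5=C6 bond would be far more strained, so the 5Z isomer should result. The step needs the ten-membered closure to outrun a six-membered closure of C6 onto C14=C15 (loss of hept-1-ene) and oligomerisation. The first is countered because ruthenium loads at the isolated terminal alkene in preference to the conjugated, electron-poor dienyl terminus or the internal cis C14=C15 bond, and from C5 the alkylidene could reach C14=C15 only through a nine-membered ring; the second is countered by high dilution and ethene removal, with benzoquinone suppressing alkene migration.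

Step 13
Reactants: 21 (5Z,7E,12R,14Z)-10-chloro-12-hydroxy-9-oxoprosta-5,7,10,14-tetraenoic acid 1,12-lactone
Product: 22 methyl (5Z,7E,12R,14Z)-10-chloro-12-hydroxy-9-oxoprosta-5,7,10,14-tetraenoate
Conditions: (+)-10-camphorsulfonic acid (cat.), MeOH, rt → 40 °C, dark
Reagents that add atoms: methanol CO
Why: Acid-catalysed transesterification by acyl–oxygen cleavage, driven by methanol as solvent, relief of medium-ring strain and restored conjugation of C5=C6 with the dienone; ionisation of the C12–O bond is disfavoured because the cation would be conjugated with the electron-poor enone, so C12 keeps its configuration.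

Step 14
Reactants: 22 methyl (5Z,7E,12R,14Z)-10-chloro-12-hydroxy-9-oxoprosta-5,7,10,14-tetraenoate
Product: 23 methyl (5Z,7E,12R,14Z)-12-acetoxy-10-chloro-9-oxoprosta-5,7,10,14-tetraenoate
Conditions: Ac2O, Et3N, DMAP (cat.), CH2Cl2, 0 °C → rt
Reagents that add atoms: acetic anhydride CC(=O)OC(C)=O
Why: DMAP-catalysed acetylation of the tertiary alcohol through the acetylpyridinium ion; the C12–O bond is not broken, so the configuration is retained.

## Compound list

1 | cyclopentane-1,3-dione | O=C1CCC(=O)C1 | starting material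
2 | 3-(2-methylpropoxy)cyclopent-2-en-1-one | CC(C)COC1=CC(=O)CC1 | intermediate
3 | 2-chloro-3-(2-methylpropoxy)cyclopent-2-en-1-one | CC(C)COC1=C(Cl)C(=O)CC1 | intermediate
4 | (2Z)-oct-2-en-1-ol | CCCCC/C=C\CO | starting material
5 | (2Z)-1-bromooct-2-ene | CCCCC/C=C\CBr | intermediate
6 | lithium enolate of 3 | CC(C)COC1=C(Cl)C(O[Li])=CC1 | intermediate (not isolated)
7 | racemic 2-chloro-3-(2-methylpropoxy)-5-[(2Z)-oct-2-en-1-yl]cyclopent-2-en-1-one | CCCCC/C=C\CC1CC(OCC(C)C)=C(Cl)C1=O | intermediate
8 | potassium enolate of 7 | CCCCC/C=C\CC1=C(O[K])C(Cl)=C(OCC(C)C)C1 | intermediate (not isolated)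
9 | (5S)-2-chloro-5-hydroxy-3-(2-methylpropoxy)-5-[(2Z)-oct-2-en-1-yl]cyclopent-2-en-1-one | CCCCC/C=C\C[C@@]1(O)C(=O)C(Cl)=C(OCC(C)C)C1 | intermediate
10 | (5S)-5-(tert-butyldimethylsilyloxy)-2-chloro-3-(2-methylpropoxy)-5-[(2Z)-oct-2-en-1-yl]cyclopent-2-en-1-one | CCCCC/C=C\C[C@@]1(O[Si](C)(C)C(C)(C)C)C(=O)C(Cl)=C(OCC(C)C)C1 | intermediate
11 | (5S)-5-(tert-butyldimethylsilyloxy)-2-chloro-3-(2-methylpropoxy)-5-[(2Z)-oct-2-en-1-yl]cyclopent-2-en-1-ol (C1 epimers) | CCCCC/C=C\C[C@@]1(O[Si](C)(C)C(C)(C)C)C(O)C(Cl)=C(OCC(C)C)C1 | intermediate (not isolated)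
12 | (4S)-4-(tert-butyldimethylsilyloxy)-2-chloro-4-[(2Z)-oct-2-en-1-yl]cyclopent-2-en-1-one | CCCCC/C=C\C[C@@]1(O[Si](C)(C)C(C)(C)C)C=C(Cl)C(=O)C1 | intermediate
13 | acrolein | C=CC=O | starting material
14 | lithium enolate of 12 | CCCCC/C=C\C[C@@]1(O[Si](C)(C)C(C)(C)C)C=C(Cl)C(O[Li])=C1 | intermediate (not isolated)
15 | (4S)-4-(tert-butyldimethylsilyloxy)-2-chloro-5-(1-hydroxyprop-2-en-1-yl)-4-[(2Z)-oct-2-en-1-yl]cyclopent-2-en-1-one (diastereomer mixture) | CCCCC/C=C\C[C@@]1(O[Si](C)(C)C(C)(C)C)C=C(Cl)C(=O)C1C(O)C=C | intermediate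
16 | methanesulfonate of 15 | CCCCC/C=C\C[C@@]1(O[Si](C)(C)C(C)(C)C)C=C(Cl)C(=O)C1C(OS(C)(=O)=O)C=C | intermediate (not isolated)
17 | (4R,5E)-4-(tert-butyldimethylsilyloxy)-2-chloro-4-[(2Z)-oct-2-en-1-yl]-5-(prop-2-en-1-ylidene)cyclopent-2-en-1-one | CCCCC/C=C\C[C@@]1(O[Si](C)(C)C(C)(C)C)C=C(Cl)C(=O)/C1=C/C=C | intermediate
18 | (4R,5E)-2-chloro-4-hydroxy-4-[(2Z)-oct-2-en-1-yl]-5-(prop-2-en-1-ylidene)cyclopent-2-en-1-one | CCCCC/C=C\C[C@@]1(O)C=C(Cl)C(=O)/C1=C/C=C | intermediate
19 | hex-5-enoic acid | C=CCCCC(=O)O | starting material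
20 | (1R,5E)-3-chloro-1-[(2Z)-oct-2-en-1-yl]-4-oxo-5-(prop-2-en-1-ylidene)cyclopent-2-en-1-yl hex-5-enoate | CCCCC/C=C\C[C@@]1(OC(=O)CCCC=C)C=C(Cl)C(=O)/C1=C/C=C | intermediate
21 | (5Z,7E,12R,14Z)-10-chloro-12-hydroxy-9-oxoprosta-5,7,10,14-tetraenoic acid 1,12-lactone | CCCCC/C=C\C[C@]12OC(=O)CCC/C=C\C=C1\C(=O)C(Cl)=C2 | intermediate
22 | methyl (5Z,7E,12R,14Z)-10-chloro-12-hydroxy-9-oxoprosta-5,7,10,14-tetraenoate | CCCCC/C=C\C[C@@]1(O)C=C(Cl)C(=O)/C1=C/C=C\CCCC(=O)OC | intermediate
23 | methyl (5Z,7E,12R,14Z)-12-acetoxy-10-chloro-9-oxoprosta-5,7,10,14-tetraenoate | CCCCC/C=C\C[C@@]1(OC(C)=O)C=C(Cl)C(=O)/C1=C/C=C\CCCC(=O)OC | target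

## Step count and risk

Total steps: 14. Longest linear sequence: 13 steps (steps 1, 2 and 4–14, from cyclopentane-1,3-dione); step 3 is a one-step side branch.

Steps most likely to fail:

**Step 12.** The ruthenium carbene may load on the dienyl terminus and close a six-membered ring onto C14=C15 with loss of hept-1-ene. The hindered tertiary ester may also fail to reach the ring-closing conformation, so that oligomerisation takes over. The fallback drops the tether and builds the (5Z,7E)-diene by the classical aldol condensation, setting out from 12 and returning at 22. Commercial methyl 7-hydroxyhept-5-ynoate is semi-hydrogenated (H2, Pd/CaCO3 poisoned with Pb(OAc)2, quinoline, EtOAc) to methyl (5Z)-7-hydroxyhept-5-enoate F1. Buffered Dess–Martin oxidation (NaHCO3, CH2Cl2, 0 °C) gives methyl (5Z)-7-oxohept-5-enoate F2. Lithium enolate 14, made from 12 as in step 8, adds to F2 at −78 °C to give the aldol adduct F3. MsCl and Et3N convert F3, through its methanesulfonate F4, into methyl (5Z,7E,12R,14Z)-12-(tert-butyldimethylsilyloxy)-10-chloro-9-oxoprosta-5,7,10,14-tetraenoate F5, which is separated from geometric isomers by chromatography. HF·pyridine then gives 22, and the route resumes at step 14.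

**Step 13.** Acyl–oxygen cleavage at the hindered tertiary ester may be slow. Prolonged acid exposure could then allow 5Z to 5E isomerisation or conjugate addition of methanol to the dienone. The fallback replaces acid-catalysed alcoholysis by neutral tin-mediated hydrolysis and a separate methylation, setting out from 21 and returning at 22. Me3SnOH in 1,2-dichloroethane at 60 °C opens the lactone to (5Z,7E,12R,14Z)-10-chloro-12-hydroxy-9-oxoprosta-5,7,10,14-tetraenoic acid F6. (Trimethylsilyl)diazomethane in MeOH/toluene at 0 °C esterifies F6 to 22.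

**Step 5.** Facial selectivity of oxygen transfer to the five-membered enolate may be poor or of the wrong sense, and competing γ-deprotonation may divert the enolate. The fallback replaces reagent control by racemic oxidation and physical resolution, setting out from 7 and returning at 9. The potassium enolate 8 is oxidised with racemic 3-phenyl-2-(phenylsulfonyl)oxaziridine to racemic 2-chloro-5-hydroxy-3-(2-methylpropoxy)-5-[(2Z)-oct-2-en-1-yl]cyclopent-2-en-1-one F7. Preparative chromatography on an amylose tris(3,5-dimethylphenylcarbamate) phase separates 9 from its (5R)-enantiomer F8, which is set aside.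

## Further compounds

F1 | step 12 | methyl (5Z)-7-hydroxyhept-5-enoate | COC(=O)CCC/C=C\CO
F2 | step 12 | methyl (5Z)-7-oxohept-5-enoate | COC(=O)CCC/C=C\C=O
F3 | step 12 | methyl (5Z,14Z)-12-(tert-butyldimethylsilyloxy)-10-chloro-7-hydroxy-9-oxoprosta-5,10,14-trienoate (12S by CIP, diastereomer mixture at C7 and C8) | CCCCC/C=C\C[C@@]1(O[Si](C)(C)C(C)(C)C)C=C(Cl)C(=O)C1C(O)/C=C\CCCC(=O)OC
F4 | step 12 | 7-methanesulfonate of F3 | CCCCC/C=C\C[C@@]1(O[Si](C)(C)C(C)(C)C)C=C(Cl)C(=O)C1C(OS(C)(=O)=O)/C=C\CCCC(=O)OC
F5 | step 12 | methyl (5Z,7E,12R,14Z)-12-(tert-butyldimethylsilyloxy)-10-chloro-9-oxoprosta-5,7,10,14-tetraenoate | CCCCC/C=C\C[C@@]1(O[Si](C)(C)C(C)(C)C)C=C(Cl)C(=O)/C1=C/C=C\CCCC(=O)OC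
F6 | step 13 | (5Z,7E,12R,14Z)-10-chloro-12-hydroxy-9-oxoprosta-5,7,10,14-tetraenoic acid | CCCCC/C=C\C[C@@]1(O)C=C(Cl)C(=O)/C1=C/C=C\CCCC(=O)O
F7 | step 5 | racemic 2-chloro-5-hydroxy-3-(2-methylpropoxy)-5-[(2Z)-oct-2-en-1-yl]cyclopent-2-en-1-one | CCCCC/C=C\CC1(O)C(=O)C(Cl)=C(OCC(C)C)C1
F8 | step 5 | (5R)-2-chloro-5-hydroxy-3-(2-methylpropoxy)-5-[(2Z)-oct-2-en-1-yl]cyclopent-2-en-1-one | CCCCC/C=C\C[C@]1(O)C(=O)C(Cl)=C(OCC(C)C)C1
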